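**Retrosynthetic overview**
1. Target 25 comes from phenol 24 (ring C as a 3-aryloxy-5-isopropyl-2-methylphenol) by Teuber para-oxidation. The carbonyl next to C–CH3 is the benzannulation oxygen; the other carbonyl is installed last.
2. Ring C of 24 comes from a Danheiser benzannulation of aryl 1-propynyl ether 14 (the two ring C carbons that carry OAr and CH3) with the vinylketene from 3-isopropylcyclobutenone 19 (the other four ring C carbons). Both bonds from the alkyne carbons to the flanking (future) carbonyl carbons form in this one operation.
3. Enabling feature: in ring C the carbon bearing the aryloxy oxygen and its neighbour bearing CH3 form an enol-ether C=C (ArO–C=C–CH3, an ynol ether at the alkyne oxidation level) set between the two carbonyl carbons. Its polarisation lets the alkyne bridge the carbonyl carbon and the α-CH of a four-carbon vinylketene with one regiochemistry.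
4. 14 comes from phenol 8 (rings A–B), trichloroethylene and MeI. 8 comes from 4-methoxythymol 3 and bromoquinone 5 (addition–elimination), then reduction and site-selective O-methylation. Both 3 and 5 come from thymol.
5. Ring order: A (from thymol), B (from thymol via its quinone), then a transient four-membered ring and finally six-membered ring C.

Key step: step 11

Remark: the target has no stereocentre and no stereogenic double bond, so no configuration has to be set. Rings are lettered A (terminal anisole ring), B (central ring) and C (quinone ring).

**Step 1**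
Reactants: 1 thymol (2-isopropyl-5-methylphenol)
Product: 2 4-bromothymol (4-bromo-2-isopropyl-5-methylphenol)
Conditions: NBS (1.0 equiv), MeCN, 0 °C → rt
Reagents that add atoms: N-bromosuccinimide, O=C1CCC(=O)N1Br
Why: Electrophilic bromination of a phenol with NBS in acetonitrile is para-selective, and the para position of thymol is its least hindered activated site.

**Step 2**
Reactants: 2 4-bromothymol
Product: 3 4-methoxythymol (2-isopropyl-4-methoxy-5-methylphenol)
Conditions: NaOMe (5 equiv), CuI (10 mol%), DMF–MeOH, 110 °C; aq. HCl work-up
Reagents that add atoms: sodium methoxide, [Na+].[O-]C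
Why: Copper-catalysed Ullmann-type methanolysis of an aryl bromide tolerates a free phenol (present as its phenoxide) and should replace Br by OMe.

**Step 3**
Reactants: 3 4-methoxythymol
Product: 4 2-bromo-6-isopropyl-4-methoxy-3-methylphenol
Conditions: NBS (1.0 equiv), iPr2NH (10 mol%), CH2Cl2, 0 °C
Reagents that add atoms: N-bromosuccinimide, O=C1CCC(=O)N1Br
Why: Amine-catalysed NBS bromination of phenols is ortho-selective, and the only free ortho position of 3 lies between OH and CH3 (the other free ring position is meta to OH and flanked by OMe and isopropyl).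

**Step 4**
Reactants: 4 2-bromo-6-isopropyl-4-methoxy-3-methylphenol
Product: 5 3-bromo-5-isopropyl-2-methyl-1,4-benzoquinone
Conditions: PhI(OAc)2 (1.1 equiv), MeCN–H2O (2:1), 0 °C
Reagents that add atoms: water, O
Why: Oxidative demethylation of a para-methoxyphenol by PhI(OAc)2 in aqueous acetonitrile (water adds at the OMe-bearing carbon and methanol is lost) should give the para-quinone with the bromine untouched.

**Step 5**
Reactants: 5 3-bromo-5-isopropyl-2-methyl-1,4-benzoquinone; 3 4-methoxythymol
Product: 6 5-isopropyl-3-(2-isopropyl-4-methoxy-5-methylphenoxy)-2-methyl-1,4-benzoquinone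
Conditions: K2CO3 (1.5 equiv), DMF, 0 °C → rt
Reagents that add atoms: none
Why: Addition–elimination (vinylogous acyl substitution) of a phenoxide at the bromine-bearing carbon of a halo-quinone should occur, since the competing conjugate addition at the free CH is hindered by the neighbouring isopropyl group and has no leaving group.

**Step 6**
Reactants: 6 aryloxyquinone
Product: 8 diaryl ether phenol 2-(2-isopropyl-4-methoxy-5-methylphenoxy)-6-isopropyl-4-methoxy-3-methylphenol, via hydroquinone 7 (not isolated)
Conditions: H2 (1 atm), Pd/C (5 mol%), acetone, rt; filtered under argon; then K2CO3 (1.1 equiv), MeI (1.0 equiv), rt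
Reagents that add atoms: methyl iodide, CI
Why: Catalytic hydrogenation reduces the quinone to hydroquinone 7, and Williamson methylation with one equivalent of MeI should take place at the hydroxyl flanked by CH3 and H, not at the one buried between the isopropyl and aryloxy groups, because the two hydroxyls are of similar acidity and sterics decide.

**Step 7**
Reactants: 8 diaryl ether phenol; 9 trichloroethylene
Product: 11 (E)-1,2-dichlorovinyl ether of 8, via dichloroacetylene 10 (not isolated)
Conditions: K2CO3 (2 equiv), 9 (1.5 equiv), DMF, 70 °C
Reagents that add atoms: none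
Why: Base converts trichloroethylene into dichloroacetylene in solution, and anti addition of the phenoxide to this rod-shaped electrophile should give the (E)-dichlorovinyl aryl ether even from a di-ortho-substituted phenol (dichlorovinyl ether route to ynol ethers).

**Step 8**
Reactants: 11 (E)-1,2-dichlorovinyl ether of 8
Product: 14 aryl 1-propynyl ether of 8, via chloroethynyl ether 12 (not isolated), via lithium acetylide 13 (not isolated)
Conditions: n-BuLi (2.2 equiv), THF, −78 → −40 °C; then MeI (3 equiv), HMPA, −78 °C → rt
Reagents that add atoms: methyl iodide, CI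
Why: n-BuLi effects HCl elimination to chloroalkyne 12 and then Cl–Li exchange to acetylide 13, which is C-methylated by MeI (dichlorovinyl ether to ynol ether conversion), all at temperatures where ortho-lithiation of the anisole rings is slow.

**Step 9**
Reactants: 15 3-methyl-1-butyne; 16 trichloroacetyl chloride
Product: 18 4,4-dichloro-3-isopropylcyclobut-2-en-1-one, via dichloroketene 17 (not isolated)
Conditions: Zn–Cu couple, Et2O–DME, rt, slow addition of 16
Reagents that add atoms: none
Why: Dichloroketene generated from Cl3CCOCl and zinc undergoes regioselective (2+2) cycloaddition with a terminal alkyne, the terminal alkyne carbon bonding to the ketene carbonyl carbon, to give the 3-substituted dichlorocyclobutenone.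

**Step 10**
Reactants: 18 4,4-dichloro-3-isopropylcyclobut-2-en-1-one
Product: 19 3-isopropylcyclobut-2-en-1-one
Conditions: Zn dust, AcOH, TMEDA, EtOH, 0 °C → rt
Reagents that add atoms: none
Why: Zinc/acetic acid reductive dechlorination of an α,α-dichlorocyclobutenone, buffered with TMEDA against ring opening, should give the parent 3-alkylcyclobutenone.

**Step 11**
Reactants: 14 aryl 1-propynyl ether of 8; 19 3-isopropylcyclobut-2-en-1-one
Product: 24 ring C phenol 3-[2-(2-isopropyl-4-methoxy-5-methylphenoxy)-6-isopropyl-4-methoxy-3-methylphenoxy]-5-isopropyl-2-methylphenol, via vinylketene 20 (not isolated), via vinylcyclobutenone 21 (not isolated), via dienylketene 22 (not isolated), via cyclohexadienone 23 (not isolated)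
Conditions: 19 (2.0 equiv), PhMe (0.4 M), 80 → 110 °C, sealed tube; then KOH, MeOH, rt (cleaves any aryl ester formed from excess ketene)
Reagents that add atoms: none
Why: Heating opens 19 by 4π-electrocyclic ring opening to vinylketene 20, whose ketene C=C undergoes (2+2) cycloaddition with ynol ether 14 to give vinylcyclobutenone 21; a second 4π opening gives dienylketene 22, 6π-electrocyclization gives cyclohexadienone 23, and tautomerization gives phenol 24. The closest known reaction type is the Danheiser benzannulation of cyclobutenones with 1-alkynyl ethers, siloxyalkynes and ynamides. The transient four-membered ring closes by ketene–alkyne (2+2) cycloaddition, and ring C closes by thermal 6π-electrocyclic closure of the dienylketene (ketene carbon onto the terminal CH2). No stereocentre survives, since the one sp3 centre of 21 is racemic and is destroyed on ring opening. The step needs one regiochemistry, the CH3-bearing alkyne carbon bonding to the ketene carbonyl carbon and the O-bearing carbon to the ketene α-CH; the oxygen lone pair of the ynol ether secures it by making the CH3-bearing carbon the nucleophilic terminus, and the aryl group of 14, twisted out of conjugation by its two ortho substituents, leaves that lone pair to the alkyne. The ketene α-carbon is an unsubstituted CH, which lets the hindered O-bearing carbon bond to it, and an aryl ynol ether has no O-alkyl β-hydrogen for retro-ene loss at the reaction temperature.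

**Step 12**
Reactants: 24 ring C phenol
Product: 25 target, 3-[2-(2-isopropyl-4-methoxy-5-methylphenoxy)-6-isopropyl-4-methoxy-3-methylphenoxy]-5-isopropyl-2-methyl-1,4-benzoquinone
Conditions: (KSO3)2NO (Fremy's salt, 2.5 equiv), aq. KH2PO4, acetone–H2O, 0 °C → rt
Reagents that add atoms: potassium nitrosodisulfonate, [K+].[K+].[O]N(S(=O)(=O)[O-])S(=O)(=O)[O-]
Why: In the Teuber oxidation one nitroxyl radical abstracts the phenolic hydrogen and a second delivers oxygen to the free para carbon, which should give the para-quinone while rings A and B, fully etherified and without O–H, stay inert to this radical oxidant.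

**Compound list**
1 | thymol (2-isopropyl-5-methylphenol) | Cc1ccc(C(C)C)c(O)c1 | starting material
2 | 4-bromothymol (4-bromo-2-isopropyl-5-methylphenol) | Cc1cc(O)c(C(C)C)cc1Br | intermediate
3 | 4-methoxythymol (2-isopropyl-4-methoxy-5-methylphenol) | COc1cc(C(C)C)c(O)cc1C | intermediate
4 | 2-bromo-6-isopropyl-4-methoxy-3-methylphenol | COc1cc(C(C)C)c(O)c(Br)c1C | intermediate
5 | 3-bromo-5-isopropyl-2-methyl-1,4-benzoquinone | CC1=C(Br)C(=O)C(C(C)C)=CC1=O | intermediate
6 | 5-isopropyl-3-(2-isopropyl-4-methoxy-5-methylphenoxy)-2-methyl-1,4-benzoquinone | COc1cc(C(C)C)c(OC2=C(C)C(=O)C=C(C(C)C)C2=O)cc1C | intermediate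
7 | hydroquinone of 6: 2-(2-isopropyl-4-methoxy-5-methylphenoxy)-6-isopropyl-3-methylbenzene-1,4-diol | COc1cc(C(C)C)c(Oc2c(C)c(O)cc(C(C)C)c2O)cc1C | intermediate
8 | diaryl ether phenol: 2-(2-isopropyl-4-methoxy-5-methylphenoxy)-6-isopropyl-4-methoxy-3-methylphenol | COc1cc(C(C)C)c(Oc2c(C)c(OC)cc(C(C)C)c2O)cc1C | intermediate
9 | trichloroethylene | ClC=C(Cl)Cl | starting material
10 | dichloroacetylene | ClC#CCl | intermediate
11 | (E)-1,2-dichlorovinyl ether of 8 (the two chlorines trans) | COc1cc(C(C)C)c(Oc2c(C)c(OC)cc(C(C)C)c2O/C(Cl)=C\Cl)cc1C | intermediate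
12 | chloroethynyl ether of 8 | COc1cc(C(C)C)c(Oc2c(C)c(OC)cc(C(C)C)c2OC#CCl)cc1C | intermediate
13 | lithium aryloxyacetylide of 8 | COc1cc(C(C)C)c(Oc2c(C)c(OC)cc(C(C)C)c2OC#C[Li])cc1C | intermediate
14 | aryl 1-propynyl ether of 8 (ArO–C≡C–CH3) | COc1cc(C(C)C)c(Oc2c(C)c(OC)cc(C(C)C)c2OC#CC)cc1C | intermediate
15 | 3-methyl-1-butyne | CC(C)C#C | starting material
16 | trichloroacetyl chloride | ClC(Cl)(Cl)C(Cl)=O | starting material
17 | dichloroketene | ClC(Cl)=C=O | intermediate
18 | 4,4-dichloro-3-isopropylcyclobut-2-en-1-one | CC(C)C1=CC(=O)C1(Cl)Cl | intermediate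
19 | 3-isopropylcyclobut-2-en-1-one | CC(C)C1=CC(=O)C1 | intermediate
20 | vinylketene: 3-isopropylbuta-1,3-dien-1-one | CC(C)C(=C)C=C=O | intermediate
21 | vinylcyclobutenone: 3-aryloxy-2-methyl-4-(3-methylbut-1-en-2-yl)cyclobut-2-en-1-one (racemic, aryl = ring A–B unit of 8) | COc1cc(C(C)C)c(Oc2c(C)c(OC)cc(C(C)C)c2OC2=C(C)C(=O)C2C(=C)C(C)C)cc1C | intermediate
22 | dienylketene: 3-aryloxy-5-isopropyl-2-methylhexa-1,3,5-trien-1-one, ketene carbon and vinyl group cis across the central C=C | COc1cc(C(C)C)c(Oc2c(C)c(OC)cc(C(C)C)c2O/C(=C/C(=C)C(C)C)C(C)=C=O)cc1C | intermediate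
23 | cyclohexadienone: 3-aryloxy-5-isopropyl-2-methylcyclohexa-2,4-dien-1-one | COc1cc(C(C)C)c(Oc2c(C)c(OC)cc(C(C)C)c2OC2=C(C)C(=O)CC(C(C)C)=C2)cc1C | intermediate
24 | ring C phenol: 3-[2-(2-isopropyl-4-methoxy-5-methylphenoxy)-6-isopropyl-4-methoxy-3-methylphenoxy]-5-isopropyl-2-methylphenol | COc1cc(C(C)C)c(Oc2c(C)c(OC)cc(C(C)C)c2Oc2cc(C(C)C)cc(O)c2C)cc1C | intermediate
25 | target: 3-[2-(2-isopropyl-4-methoxy-5-methylphenoxy)-6-isopropyl-4-methoxy-3-methylphenoxy]-5-isopropyl-2-methyl-1,4-benzoquinone | COc1cc(C(C)C)c(Oc2c(C)c(OC)cc(C(C)C)c2OC2=C(C)C(=O)C=C(C(C)C)C2=O)cc1C | target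

**Step count and risks**
Total step count: 12. Longest linear sequence: 10 steps (steps 1–8, 11 and 12, from thymol); steps 9 and 10 form the short branch to 19.

Steps most likely to fail:

1. Step 11 (key step). The vinylketene 20 may be consumed by dimerisation, or by acylating the product, faster than it is trapped by the hindered and only moderately nucleophilic aryloxyalkyne 14, so that the ketene–alkyne cycloaddition never becomes productive. The fallback abandons ring construction and brings ring C in preformed. It sets out from phenol 8 and bromoquinone 5: the phenoxide of 8 (K2CO3 or Cs2CO3, DMF, 0 °C → rt) would displace bromide from 5 by the same addition–elimination used in step 5. It comes back to the route directly at target 25 and makes no new compound.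

2. Step 6. The O-methylation may show poor site selectivity, with reaction at the hindered hydroxyl or double methylation competing. The fallback fixes the oxygen pattern before the diaryl ether is made and sets out from bromophenol 4. Benzylation (BnBr, K2CO3, DMF) would give benzyl ether F1. Ullmann-type diaryl ether coupling of F1 with 4-methoxythymol 3 (CuI, picolinic acid, K3PO4, DMSO, 100 °C) would give protected diaryl ether F2. Hydrogenolysis (H2, Pd/C, EtOAc) would return to the route at phenol 8.

3. Step 12. The second nitroxyl radical may attack the ortho carbon instead of the para carbon, which lies between the isopropyl and aryloxy groups, leading to ortho-quinone formation or stalled conversion. The fallback introduces the para heteroatom by an ionic electrophile and sets out from phenol 24. Para-nitrosation (NaNO2, aq. HCl, EtOH, 0 °C) would give nitrosophenol F3 (quinone monooxime tautomer). Reduction (Na2S2O4, aq. EtOH) would give aminophenol F4. Oxidation (FeCl3, aq. HCl, rt), with hydrolysis of the quinone imine, would return to the route at target 25.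

**Further compounds**
F0 | step 11 | none | none
F1 | step 6 | benzyl ether of 4: 2-(benzyloxy)-3-bromo-1-isopropyl-5-methoxy-4-methylbenzene | COc1cc(C(C)C)c(OCc2ccccc2)c(Br)c1C
F2 | step 6 | benzyl ether of 8 | COc1cc(C(C)C)c(Oc2c(C)c(OC)cc(C(C)C)c2OCc2ccccc2)cc1C
F3 | step 12 | 4-nitroso derivative of 24 (nitroso group para to the ring C hydroxyl) | COc1cc(C(C)C)c(Oc2c(C)c(OC)cc(C(C)C)c2Oc2c(C)c(O)cc(C(C)C)c2N=O)cc1C
F4 | step 12 | 4-amino derivative of 24 (amino group para to the ring C hydroxyl) | COc1cc(C(C)C)c(Oc2c(C)c(OC)cc(C(C)C)c2Oc2c(C)c(O)cc(C(C)C)c2N)cc1C
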